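## Retrosynthetic overview

1. The target is reached from 8,11-dihydroxyguai-4-en-3-one by acylating first the secondary C8 hydroxyl (propanoate), then the tertiary C11 hydroxyl (acetate).
2. Ring A (cyclopentenone, C1–C5) comes from aldol condensation of C4 onto C5 in a 2-(2-oxobutyl)cycloheptanone; the 1,4-diketone comes from hydration of a but-2-ynyl chain on C1.
3. Ring B (C1, C5–C10) comes from a cyclohepta-1,4-diene bis(silyl enol ether) with a removable ester on C6: the C8 ketone is unmasked and reduced, and the ester is lost.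
4. Key disconnection C1–C10 (with C6–C7): formal (4+3) of a 2-siloxydiene (C7=C8–C9=C10) with a rhodium siloxyvinylcarbenoid (C6–C5=C1), i.e. cyclopropanation then Cope rearrangement of a cis-divinylcyclopropane. The enabling feature: in ring B, C5 (a ketone once ring A is opened by retro-aldol) and C8 (the ester-bearing carbinol) are 1,4-related oxygenated carbons flanking the single sp3 carbon C7. Ring B therefore maps onto a cyclohepta-1,4-diene with enol ethers C5=C6 and C8=C9 and the saturated C1–C10 bond opposite C7.
5. Ring order: cyclopropane (transient), then seven-membered ring B, then five-membered ring A.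

Key step: step 6

Remark on numbering: guaiane numbering of the target is used for positions throughout (ring A = C1–C5, ring B = C1, C5–C10, C11 = carbinol carbon, C14 = methyl on C10, C15 = methyl on C4).

Assumption: Rh2(S-PTAD)4 is taken to deliver the carbenoid to the face of the C7=C8 bond of 9 that gives 11 as drawn; if the sense of induction is the opposite one, Rh2(R-PTAD)4 is used with no other change.

## Route

Step 1
Reactants: 1 methyl acetoacetate; 2 1-bromobut-2-yne
Product: 3 methyl 3-oxooct-6-ynoate
Conditions: NaH, THF, 0 °C; n-BuLi, 0 °C; 2, 0 °C to rt; then 1 M HCl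
Reagents that add atoms: none
Why: Dianion (γ-) alkylation of a β-keto ester, in which the more basic terminal carbanion is alkylated by the propargylic bromide, puts C2, C3, C4 and C15 on the future C1; no stereocentre is formed.

Step 2
Reactants: 3 methyl 3-oxooct-6-ynoate
Product: 4 methyl 2-diazo-3-oxooct-6-ynoate
Conditions: 4-acetamidobenzenesulfonyl azide, Et3N, MeCN, 0 °C to rt
Reagents that add atoms: 4-acetamidobenzenesulfonyl azide, CC(=O)Nc1ccc(cc1)S(=O)(=O)N=[N+]=[N-]
Why: Regitz diazo transfer to the activated methylene of a β-keto ester is general and leaves the internal alkyne untouched; no stereocentre is formed.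

Step 3
Reactants: 4 methyl 2-diazo-3-oxooct-6-ynoate
Product: 5 methyl (3Z)-3-[(tert-butyldimethylsilyl)oxy]-2-diazooct-3-en-6-ynoate
Conditions: TBSOTf, Et3N, CH2Cl2, 0 °C
Reagents that add atoms: tert-butyldimethylsilyl trifluoromethanesulfonate, CC(C)(C)[Si](C)(C)OS(=O)(=O)C(F)(F)F
Why: Soft enolisation and O-silylation of a 2-diazo-3-oxo ester (the standard entry to siloxyvinyldiazoacetates) can only enolise toward the CH2 group and should give the Z enol ether, which places the butynyl group on the outside of the later Cope transition state.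

Step 4
Reactants: 6 (E)-pent-3-en-2-one; 7 acetone
Product: 8 (E)-6-hydroxy-6-methylhept-2-en-4-one
Conditions: LiN(iPr)2, THF, −78 °C; 7, −78 °C; AcOH quench at −78 °C
Reagents that add atoms: none
Why: Kinetic deprotonation of the enone at its α′-methyl group and aldol addition to acetone gives the tertiary β-hydroxy ketone that carries C11–C13, and the cold acidic quench is meant to prevent retro-aldol cleavage; no stereocentre is formed.

Step 5
Reactants: 8 (E)-6-hydroxy-6-methylhept-2-en-4-one
Product: 9 (2E,4Z)-6-methyl-4,6-bis(triethylsilyloxy)hepta-2,4-diene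
Conditions: Et3SiOTf (2.3 equiv), Et3N, CH2Cl2, −78 to 0 °C
Reagents that add atoms: triethylsilyl trifluoromethanesulfonate, CC[Si](CC)(CC)OS(=O)(=O)C(F)(F)F
Why: The silyl triflate/amine pair silylates the tertiary alcohol and enolises the ketone on its α′ side to the 2-siloxydiene; the Z enol ether (silyloxy cis to the bulky carbinol carbon, avoiding allylic strain with the propenyl group) is expected, and this geometry later places C11 trans to the propenyl group on the cyclopropane.

Step 6
Reactants: 5 methyl (3Z)-3-[(tert-butyldimethylsilyl)oxy]-2-diazooct-3-en-6-ynoate; 9 (2E,4Z)-6-methyl-4,6-bis(triethylsilyloxy)hepta-2,4-diene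
Product: 11 methyl (3S,4S,7R)-3-(but-2-yn-1-yl)-2-[(tert-butyldimethylsilyl)oxy]-4-methyl-6-(triethylsilyloxy)-7-[2-(triethylsilyloxy)propan-2-yl]cyclohepta-1,5-diene-1-carboxylate, via cis-divinylcyclopropane 10 (not isolated)
Conditions: Rh2(S-PTAD)4 [dirhodium tetrakis((S)-N-phthalimido-1-adamantylacetate)] (1 mol %), hexane, −20 °C, slow addition of 5 to 9 (1.5 equiv); then 50 °C
Reagents that add atoms: none
Why: The rhodium carboxylate converts 5 into a donor/acceptor siloxyvinylcarbenoid that cyclopropanates the silyloxy-bearing C7=C8 bond of 9 in a concerted, asynchronous [2+1] addition with its vinyl group delivered cis to the propenyl group, and the cis-divinylcyclopropane 10 then undergoes a strain-driven Cope rearrangement through a boat transition state in which the C6–C8 bond (flanked by the silyloxy donor and the ester acceptor) breaks and the C1–C10 bond forms. The closest known reaction type is the tandem cyclopropanation/Cope rearrangement (formal (4+3) cycloaddition) of siloxyvinyldiazoacetates with dienes under chiral dirhodium tetracarboxylates. The three-membered ring closes by carbene addition and the seven-membered ring by the [3,3]-sigmatropic ring expansion, that is by joining C1 and C10, the two alkene termini held together by the cyclopropane. C7 is set by the catalyst (choice of enol-ether face) together with the Z enol ether geometry of 9, which places the C11 carbinol group trans to both alkenyl groups; C10 is set by the E-propenyl geometry and the boat transition state (methyl cis to the C7 side chain); C1 is set by the Z geometry of 5 (butynyl cis to both, the sense that is corrected by equilibration in step 10). The step needs site selectivity for the enol-ether double bond over the trans-propenyl bond and the internal alkyne, and carbenoid rather than vinylogous reactivity; the first is secured by the electron-rich silyl enol ether set against two π-systems that are poor substrates for donor/acceptor rhodium carbenoids, the second by the substituted vinyl terminus and the hydrocarbon solvent.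

Step 7
Reactants: 11 cycloheptadiene bis(silyl enol ether)
Product: 12 methyl (3S,4S,7R)-3-(but-2-yn-1-yl)-2-[(tert-butyldimethylsilyl)oxy]-4-methyl-6-oxo-7-[2-(triethylsilyloxy)propan-2-yl]cyclohept-1-ene-1-carboxylate
Conditions: AcOH/THF/H2O (3:1:1), 0 °C
Reagents that add atoms: none
Why: The simple triethylsilyl enol ether is protonated at C9 and hydrolysed by dilute acetic acid much faster than the push–pull β-silyloxy enoate (C5=C6) or the tertiary silyl ether, so only the C8 ketone should be released, and the short cold exposure is meant to leave the C7 centre next to it untouched.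

Step 8
Reactants: 12 C8 ketone
Product: 13 methyl (3S,4S,6R,7S)-3-(but-2-yn-1-yl)-2-[(tert-butyldimethylsilyl)oxy]-6-hydroxy-4-methyl-7-[2-(triethylsilyloxy)propan-2-yl]cyclohept-1-ene-1-carboxylate
Conditions: LiBH(sec-Bu)3 (L-Selectride), THF, −78 °C; then H2O
Reagents that add atoms: none
Why: In this bulky-hydride reduction of a 2-substituted cycloheptanone the hydride should attack C8 from the face opposite the large C7 substituent, so that the new hydroxyl is cis to it (8R in guaiane numbering), while the vinylogous carbonate is inert at −78 °C.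

Step 9
Reactants: 13 C8 alcohol
Product: 15 (2S,3S,5R,6S)-2-(but-2-yn-1-yl)-5-hydroxy-6-(2-hydroxypropan-2-yl)-3-methylcycloheptan-1-one, via enolised keto ester 14 (not isolated)
Conditions: Bu4NF, THF, 0 °C to rt; then LiCl, DMSO/H2O, 140 °C
Reagents that add atoms: none
Why: Fluoride cleaves the enol silyl ether (releasing the β-keto ester) and the tertiary silyl ether, and Krapcho dealkoxycarbonylation then removes the ester that served as the carbenoid acceptor group; C7, C8 and C10 are not enolisable, and any epimerisation at C1 is without consequence because C1 is equilibrated in step 10.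

Step 10
Reactants: 15 alkynyl ketone diol
Product: 17 (1R,7S,8R,10S)-8,11-dihydroxyguai-4-en-3-one, via diketone 16 (not isolated)
Conditions: NaAuCl4·2H2O (2 mol %), MeOH/H2O (10:1), 65 °C; then KOH, 65 °C
Reagents that add atoms: water, O
Why: Carbonyl-assisted (5-exo) hydration of the 4-alkynone under trivalent gold catalysis should place the new ketone on C3, and hydroxide then effects the intramolecular aldol condensation of C4 onto C5 to the tetrasubstituted cyclopentenone; C1, enolisable before ring closure and γ-enolisable after it, should equilibrate to the configuration with C2 trans to the C10 methyl group (1R), which is expected to be the more stable one.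

Step 11
Reactants: 17 enone diol
Product: 18 (1R,7S,8R,10S)-11-hydroxy-8-(propanoyloxy)guai-4-en-3-one
Conditions: (EtCO)2O, pyridine, DMAP (cat.), CH2Cl2, 0 °C to rt
Reagents that add atoms: propanoic anhydride, CCC(=O)OC(=O)CC
Why: DMAP-catalysed acylation should distinguish the secondary C8 hydroxyl from the tertiary C11 hydroxyl; no stereocentre is touched.

Step 12
Reactants: 18 hydroxy propanoate
Product: 19 (1R,7S,8R,10S)-11-acetoxy-8-(propanoyloxy)guai-4-en-3-one (target)
Conditions: Ac2O, Sc(OTf)3 (2 mol %), MeCN, −20 °C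
Reagents that add atoms: acetic anhydride, CC(=O)OC(C)=O
Why: Lewis-acid-catalysed acetylation with Sc(OTf)3 is a known way to esterify tertiary alcohols at low temperature, chosen here to avoid elimination and acyl exchange.

## Compound list

1 | methyl acetoacetate | COC(=O)CC(C)=O | starting material
2 | 1-bromobut-2-yne | CC#CCBr | starting material
3 | methyl 3-oxooct-6-ynoate | COC(=O)CC(=O)CCC#CC | intermediate
4 | methyl 2-diazo-3-oxooct-6-ynoate | COC(=O)C(=[N+]=[N-])C(=O)CCC#CC | intermediate
5 | methyl (3Z)-3-[(tert-butyldimethylsilyl)oxy]-2-diazooct-3-en-6-ynoate | COC(=O)C(=[N+]=[N-])/C(O[Si](C)(C)C(C)(C)C)=C/CC#CC | intermediate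
6 | (E)-pent-3-en-2-one | C/C=C/C(C)=O | starting material
7 | acetone | CC(C)=O | starting material
8 | (E)-6-hydroxy-6-methylhept-2-en-4-one | C/C=C/C(=O)CC(C)(C)O | intermediate
9 | (2E,4Z)-6-methyl-4,6-bis(triethylsilyloxy)hepta-2,4-diene | C/C=C/C(O[Si](CC)(CC)CC)=C/C(C)(C)O[Si](CC)(CC)CC | intermediate
10 | methyl 1-[(1Z)-1-[(tert-butyldimethylsilyl)oxy]hex-1-en-4-yn-1-yl]-2-[(1E)-prop-1-en-1-yl]-2-(triethylsilyloxy)-3-[2-(triethylsilyloxy)propan-2-yl]cyclopropane-1-carboxylate (the two alkenyl groups cis, the C3 side chain trans to both) | COC(=O)[C@]1(/C(O[Si](C)(C)C(C)(C)C)=C/CC#CC)[C@H](C(C)(C)O[Si](CC)(CC)CC)[C@@]1(O[Si](CC)(CC)CC)/C=C/C | intermediate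
11 | methyl (3S,4S,7R)-3-(but-2-yn-1-yl)-2-[(tert-butyldimethylsilyl)oxy]-4-methyl-6-(triethylsilyloxy)-7-[2-(triethylsilyloxy)propan-2-yl]cyclohepta-1,5-diene-1-carboxylate (substituents at C3, C4 and C7 all cis) | CC[Si](CC)(CC)OC1=C[C@H](C)[C@H](CC#CC)C(O[Si](C)(C)C(C)(C)C)=C(C(=O)OC)[C@@H]1C(C)(C)O[Si](CC)(CC)CC | intermediate
12 | methyl (3S,4S,7R)-3-(but-2-yn-1-yl)-2-[(tert-butyldimethylsilyl)oxy]-4-methyl-6-oxo-7-[2-(triethylsilyloxy)propan-2-yl]cyclohept-1-ene-1-carboxylate | O=C1C[C@H](C)[C@H](CC#CC)C(O[Si](C)(C)C(C)(C)C)=C(C(=O)OC)[C@@H]1C(C)(C)O[Si](CC)(CC)CC | intermediate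
13 | methyl (3S,4S,6R,7S)-3-(but-2-yn-1-yl)-2-[(tert-butyldimethylsilyl)oxy]-6-hydroxy-4-methyl-7-[2-(triethylsilyloxy)propan-2-yl]cyclohept-1-ene-1-carboxylate | O[C@@H]1C[C@H](C)[C@H](CC#CC)C(O[Si](C)(C)C(C)(C)C)=C(C(=O)OC)[C@@H]1C(C)(C)O[Si](CC)(CC)CC | intermediate
14 | methyl (3S,4S,6R,7S)-3-(but-2-yn-1-yl)-2,6-dihydroxy-7-(2-hydroxypropan-2-yl)-4-methylcyclohept-1-ene-1-carboxylate (β-keto ester drawn as its enol) | O[C@@H]1C[C@H](C)[C@H](CC#CC)C(O)=C(C(=O)OC)[C@@H]1C(C)(C)O | intermediate
15 | (2S,3S,5R,6S)-2-(but-2-yn-1-yl)-5-hydroxy-6-(2-hydroxypropan-2-yl)-3-methylcycloheptan-1-one | O[C@@H]1C[C@H](C)[C@H](CC#CC)C(=O)C[C@@H]1C(C)(C)O | intermediate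
16 | (2S,3S,5R,6S)-5-hydroxy-6-(2-hydroxypropan-2-yl)-3-methyl-2-(2-oxobutyl)cycloheptan-1-one | O[C@@H]1C[C@H](C)[C@H](CC(=O)CC)C(=O)C[C@@H]1C(C)(C)O | intermediate
17 | (1R,7S,8R,10S)-8,11-dihydroxyguai-4-en-3-one | O[C@@H]1C[C@H](C)[C@H]2CC(=O)C(C)=C2C[C@@H]1C(C)(C)O | intermediate
18 | (1R,7S,8R,10S)-11-hydroxy-8-(propanoyloxy)guai-4-en-3-one | CCC(=O)O[C@@H]1C[C@H](C)[C@H]2CC(=O)C(C)=C2C[C@@H]1C(C)(C)O | intermediate
19 | (1R,7S,8R,10S)-11-acetoxy-8-(propanoyloxy)guai-4-en-3-one | CCC(=O)O[C@@H]1C[C@H](C)[C@H]2CC(=O)C(C)=C2C[C@@H]1C(C)(C)OC(C)=O | target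

## Step count and risks

Total step count: 12. Longest linear sequence: 10 steps (steps 1, 2, 3, 6, 7, 8, 9, 10, 11, 12).

**Step 6.** Carbenoid transfer to the hindered, trisubstituted enol ether may be too slow (carbene dimerisation), may run through the vinylogous position or a zwitterion to five-membered products, or may show poor face selectivity. The fallback separates the two events and uses a small acceptor carbenoid. It sets out from 9.
- Commercial hex-4-ynoic acid is converted with oxalyl chloride into hex-4-ynoyl chloride F1, and with diazomethane into 1-diazohept-5-yn-2-one F2.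
- Cyclopropanation of the enol-ether double bond of 9 with F2 under CuOTf (monovalent copper) and a chiral bis(oxazoline) ligand should give the siloxycyclopropyl ketone 1-{2-[(E)-prop-1-enyl]-2-(triethylsilyloxy)-3-[2-(triethylsilyloxy)propan-2-yl]cyclopropyl}hex-4-yn-1-one F3. The sense and level of induction would have to be established, and the enantiomers could otherwise be separated on a chiral stationary phase at the stage of 15.
- Enol silylation toward C1 (LiN(iPr)2, TBSCl, THF/HMPA) gives the silyl enol ether of the cis-2-vinylcyclopropyl ketone F4.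
- On warming (80–110 °C) F4 undergoes the classical divinylcyclopropane Cope ring expansion to the ester-free cycloheptadiene bis(silyl enol ether) F5. Any trans isomer should funnel in through reversible opening of the donor–acceptor ring.
- Hydrolysis of the triethylsilyl enol ether as in step 7 gives the C8 ketone F6, reduction as in step 8 gives the C8 alcohol F7, and Bu4NF then removes the remaining silyl groups. The route is rejoined at 15.

**Step 10.** Hydration may take the wrong regiochemical course or stop at a fused furan, and equilibration at C1 under hydroxide may be incomplete or unfavourable. The fallback moves stereocontrol to the saturated ketone and closes ring A without hydroxide. It sets out from 15.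
- Base equilibration (DBU, toluene, 80 °C) at the cycloheptanone stage, where the 2,3-trans preference is clearest, gives (2R,3S,5R,6S)-2-(but-2-yn-1-yl)-5-hydroxy-6-(2-hydroxypropan-2-yl)-3-methylcycloheptan-1-one F10, with recycling of the cis isomer.
- Hydration alone, stopped before base, gives the trans diketone (2R,3S,5R,6S)-5-hydroxy-6-(2-hydroxypropan-2-yl)-3-methyl-2-(2-oxobutyl)cycloheptan-1-one F11.
- Amine-catalysed cyclodehydration (pyrrolidine, AcOH, toluene, 80 °C) through the enamine of the ethyl ketone closes ring A. The route is rejoined at 17.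

**Step 8.** Hydride delivery may show poor facial selectivity, or C7 may epimerise before reduction. The fallback replaces steric control by chelation control. It sets out from 12.
- Dilute HCl in THF removes the tertiary silyl ether to give the β-hydroxy ketone methyl 3-(but-2-yn-1-yl)-2-[(tert-butyldimethylsilyl)oxy]-7-(2-hydroxypropan-2-yl)-4-methyl-6-oxocyclohept-1-ene-1-carboxylate F8.
- Narasaka–Prasad reduction (Et2BOMe, NaBH4, THF/MeOH, −78 °C) proceeds through the six-membered boron chelate of O8 and O11. External hydride attacks C8 from the face opposite the carbocycle that bridges C7 and C8, which puts O8 cis to C11 in the diol methyl 3-(but-2-yn-1-yl)-2-[(tert-butyldimethylsilyl)oxy]-6-hydroxy-7-(2-hydroxypropan-2-yl)-4-methylcyclohept-1-ene-1-carboxylate F9.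
- F9 is taken through the conditions of step 9 (it gives 14 on desilylation). The route is rejoined at 15.

Further compounds
F1 | step 6 | hex-4-ynoyl chloride | CC#CCCC(Cl)=O
F2 | step 6 | 1-diazohept-5-yn-2-one | CC#CCCC(=O)C=[N+]=[N-]
F3 | step 6 | 1-{2-[(E)-prop-1-enyl]-2-(triethylsilyloxy)-3-[2-(triethylsilyloxy)propan-2-yl]cyclopropyl}hex-4-yn-1-one (acyl cis to propenyl, C3 side chain trans to both) | CC#CCCC(=O)[C@H]1[C@H](C(C)(C)O[Si](CC)(CC)CC)[C@@]1(O[Si](CC)(CC)CC)/C=C/C
F4 | step 6 | tert-butyl{[(1Z)-1-{2-[(E)-prop-1-enyl]-2-(triethylsilyloxy)-3-[2-(triethylsilyloxy)propan-2-yl]cyclopropyl}hex-1-en-4-yn-1-yl]oxy}dimethylsilane | CC#CC/C=C(O[Si](C)(C)C(C)(C)C)/[C@H]1[C@H](C(C)(C)O[Si](CC)(CC)CC)[C@@]1(O[Si](CC)(CC)CC)/C=C/C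
F5 | step 6 | tert-butyl{[7-(but-2-yn-1-yl)-6-methyl-4-(triethylsilyloxy)-3-[2-(triethylsilyloxy)propan-2-yl]cyclohepta-1,4-dien-1-yl]oxy}dimethylsilane (substituents at C3, C6 and C7 all cis) | CC[Si](CC)(CC)OC1=C[C@H](C)[C@H](CC#CC)C(O[Si](C)(C)C(C)(C)C)=C[C@@H]1C(C)(C)O[Si](CC)(CC)CC
F6 | step 6 | 5-(but-2-yn-1-yl)-4-[(tert-butyldimethylsilyl)oxy]-6-methyl-2-[2-(triethylsilyloxy)propan-2-yl]cyclohept-3-en-1-one (substituents at C2, C5 and C6 all cis) | O=C1C[C@H](C)[C@H](CC#CC)C(O[Si](C)(C)C(C)(C)C)=C[C@@H]1C(C)(C)O[Si](CC)(CC)CC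
F7 | step 6 | 5-(but-2-yn-1-yl)-4-[(tert-butyldimethylsilyl)oxy]-6-methyl-2-[2-(triethylsilyloxy)propan-2-yl]cyclohept-3-en-1-ol (hydroxyl and substituents at C2, C5 and C6 all cis) | O[C@@H]1C[C@H](C)[C@H](CC#CC)C(O[Si](C)(C)C(C)(C)C)=C[C@@H]1C(C)(C)O[Si](CC)(CC)CC
F8 | step 8 | methyl 3-(but-2-yn-1-yl)-2-[(tert-butyldimethylsilyl)oxy]-7-(2-hydroxypropan-2-yl)-4-methyl-6-oxocyclohept-1-ene-1-carboxylate | O=C1C[C@H](C)[C@H](CC#CC)C(O[Si](C)(C)C(C)(C)C)=C(C(=O)OC)[C@@H]1C(C)(C)O
F9 | step 8 | methyl 3-(but-2-yn-1-yl)-2-[(tert-butyldimethylsilyl)oxy]-6-hydroxy-7-(2-hydroxypropan-2-yl)-4-methylcyclohept-1-ene-1-carboxylate | O[C@@H]1C[C@H](C)[C@H](CC#CC)C(O[Si](C)(C)C(C)(C)C)=C(C(=O)OC)[C@@H]1C(C)(C)O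
F10 | step 10 | (2R,3S,5R,6S)-2-(but-2-yn-1-yl)-5-hydroxy-6-(2-hydroxypropan-2-yl)-3-methylcycloheptan-1-one | O[C@@H]1C[C@H](C)[C@@H](CC#CC)C(=O)C[C@@H]1C(C)(C)O
F11 | step 10 | (2R,3S,5R,6S)-5-hydroxy-6-(2-hydroxypropan-2-yl)-3-methyl-2-(2-oxobutyl)cycloheptan-1-one | O[C@@H]1C[C@H](C)[C@@H](CC(=O)CC)C(=O)C[C@@H]1C(C)(C)O
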